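## The problem

The target is a C20 gibberellin, a 12-oxo 7,19-dioic acid with C20 as an aldehyde, in which cyclohexane ring A is trans-fused to cyclopentane ring B, ring B is cis-fused to ring C, and rings C and D form a bicyclo[3.2.1]octane with an exocyclic C16=C17 methylene next to the C12 ketone. Twenty carbons carry seven stereocentres (C4, C5, C6, C8, C9, C10, C13), three of them quaternary (C4, C8, C10), and C4 and C10 hold the C19 acid and the C20 aldehyde 1,3-diaxial on one face of ring A. Few centres can serve as control elements: C8 fixes C9 through the cis B/C fusion and C13 through the bridge, and a stereocentre at C6 beside C8 can relay to C5 and C10, whereas C4 has no such neighbour and must come from a transition-state preference. The functionality is fragile in definite ways: a C20 alcohol closes onto a C19 ester, the C20 aldehyde forms a lactol with the C19 acid, and the 16-ene tolerates neither hydrogenation nor strong acid. In addition, C6–H is epimerisable next to C7, a C3 ketone beside the quaternary C4 ester invites retro-Claisen cleavage by alkoxides, and the axial C19 ester is too hindered to saponify. Ring D closure at C13 must also be told apart from closure at C11, the other α-carbon of the C12 ketone, which is reachable from C8 in the same way. The enabling feature is that C4, with its methyl (C18) and carboxyl (C19), lies between C3 and C5 like the α-carbon of a 2-methyl β-keto ester. C5, C10 and C9 then read on as an alkene and the β-carbon of a cyclohexenone, so one radical chain started at C4 can close ring A (C1–C5, C10) and ring B (C5, C6, C8, C9, C10).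

## Retrosynthesis

**Late functional groups (33 ⇒ 32 ⇒ 31 ⇒ 29).** No skeletal bond is cut. The C19 ester O–alkyl bond, the C20 oxidation level and the bond from C7 to the C20 oxygen are taken back, so 33 comes from aldehyde 32, hydroxy acid 31 and tetracyclic lactone 29. In 29, C7 and the C20 oxygen form one δ-lactone and C19 is a tert-butyl ester. The neighbouring choice, a C20 benzyl ether with two methyl esters, fails here: hydrogenolysis would reduce C16=C17, a free C20 alcohol closes onto a methyl C19 ester, and that ester cannot be hydrolysed beside the aldehyde. The lactone saves two protecting groups and makes C6 a non-enolisable bridgehead through every base step before it. Its price is that C7 sits on the α face. The forward steps must open the lactone with inversion at C6, oxidise C20 under neutral conditions and cleave the C19 ester at the alkyl–oxygen bond. The inversion should be downhill, because natural C7 is trans to C4 and clear of C20.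

**Ring D (29 ⇒ 28 ⇒ 27).** The C13–C16 bond is cut, leading through silyl enol ether 28 to ketone 27 with a propargyl group on C8. Cutting C12–C13 or C8–C15 instead would destroy the cyclohexenone that the radical step needs. This cut also makes the exocyclic methylene in the ring-forming step. Ketone 27 is a tricycle, and its only missing centre, C13, is fixed by the bridge. The forward reaction must enolise C12 toward C13 and not toward C11.

**Adjusting the radical product (27 ⇒ 26 ⇒ 25 ⇒ 24 ⇒ 23 ⇒ 22 ⇒ 21 ⇒ 20).** C17 is removed (C16–C17), the arm returns to a silyl-protected alcohol, and the C3 oxygen is restored. The order is forced. The C3 oxygen must go by hydrogenation of enol triflate 22 before any alkyne or alkene exists. C12 must be masked (21) while C3 is enolised. No alkoxide may be used while the C3/C4 β-keto ester is present. This leads back to 20, which carries exactly the two ketones the radical step produces.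

**Key disconnection (20 ⇒ 19).** C4–C5 and C9–C10 are cut. Two rings and four stereocentres (C4, C5, C9, C10) fall away, leaving lactone 19 with two stereocentres (C6, C8), a 2-methyl β-keto ester and a 4,4-disubstituted cyclohexenone. An open-chain C7 ester with a C20 ether would leave the face of the C5=C10 alkene and the A/B fusion to acyclic control. Tying C7 to the C20 oxygen puts the alkene in a six-membered ring, so the C8 substituent on the adjacent ring carbon blocks one face and ring B can only close cis to it. The forward reaction is an oxidative radical bicyclisation by trivalent manganese, ended by hydrogen transfer to C11.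

**Lactone and side chain (19 ⇒ 18 ⇒ 14 + 17; 17 ⇒ 15 + 16).** The C5=C10 bond is cut by ring-closing metathesis, which gives the required alkene geometry without a selective olefination. The ester bond at the C20 oxygen is cut to acid 14 and allylic chloride 17. The C1–C2 bond of 17 is cut to the dianion of 15 and dichloride 16. The strongly basic dianion chemistry is thus kept away from the acidic C6–H of the chiral fragment. Both the alkylation and the metathesis must proceed without a base able to enolise C6.

**Enone (14 ⇒ 13 ⇒ 11 ⇒ 10).** The C12 oxygen is removed. Acid 10 has one ring alkene whose only allylic methylene is C12, so no regiochemical question arises. The acid is masked as tert-butyl ester 11 for the oxidation and freed again.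

**C6–C8 bond (10 ⇒ 7 ⇒ 5 + 6).** The bond between the tertiary C6 and the quaternary C8 is cut by an Ireland–Claisen rearrangement of ester 7, made from allylic alcohol 5 and acid 6. This is preferred to a conjugate addition on a symmetrical ring followed by desymmetrisation, because one sigmatropic shift sets both centres and carries the absolute configuration from the C11 carbinol. The forward reaction needs a defined ketene acetal geometry and one transition-state topology.

**Ring C building block (5 ⇒ 4 ⇒ 3 ⇒ 1).** The C11 carbinol comes from catalytic asymmetric reduction of enone 4. Enone 4 comes from the aromatic ring of 1 by Birch reduction, hydrolysis and silylation. The aromatic carbon bearing the side chain becomes C8 and the side chain becomes C15–C16.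

## Roads not taken

Alternative 1: The cut is C6–C8, and ring B would close last by an Ireland–Claisen ring contraction. C6 is the α-carbon of a C7 ester whose oxygen sits on C13, inside a nine-membered ring with a C8=C14 alkene. As the silyl ketene acetal, C6 bonds to C8 while the C13–O bond breaks and the alkene moves to C13=C14. This closes ring B, frees the C7 acid and gives A1.
- Merits: the hindered C6–C8 bond forms intramolecularly, and C6 and C8 are set together from one carbinol. The C13=C14 alkene beside the C12 ketal would give, after deketalisation and conjugate reduction, a C13 enolate of fixed regiochemistry for ring D. In this respect it is better than the chosen plan, which relies on kinetic enolisation (step 20) and a late C6 inversion (step 22).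
- Weak points: the contraction needs a nine-membered ring with an endocyclic trisubstituted alkene, closed by esterifying a hindered acid. Its open-chain precursor must already carry ring A with the C4/C10 quaternary pair, C5, C9 and the C13 carbinol. The hardest part of the target, the 1,3-diaxial C19/C20 array and the trans A/B relation, is left to a long linear preparation. Chair and boat transition states are closer in medium rings.
- Comparison: the chosen plan makes rings A and B and four centres in one step from a two-stereocentre precursor eleven steps from commercial materials. Against alternative 1's cleaner C13 access it sets the steric bias against C11 in 27 and a formylation fallback.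

Alternative 2: The cuts are C9–C11 and C10–C20. Irradiation at 350 nm would make a β-pivaloyloxy enone unit (C12 ketone, C11=C20), tethered through C13–C14 to C8, add across a tetrasubstituted C9=C10 alkene shared by rings A and B. Ring C and a cyclobutane would form, giving A2. Retro-aldol cleavage of C11–C20 would then reveal the C20 aldehyde and the C12 ketone.
- Merits: C10 becomes quaternary with C20 already at the aldehyde level, and the propargyl arm is in place. The route never passes through a C20 alcohol, so the lactonisation onto C19 that shapes the chosen endgame (steps 22–24) does not arise. Here alternative 2 is better.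
- Weak points: a [2+2] addition to a fully substituted ring-fusion alkene creates C9 and C10 together on a face chosen only by substituents at C5 and C8. The terminal alkyne is itself a partner for an excited enone. The enol ester can lose its geometry. Rings A and B with C4, C5, C6 and C8 must be built beforehand without help from the key step.
- Comparison: the chosen plan controls C5, C9 and C10 by ring constraints and needs no photochemistry on a crowded alkene. It pays with three extra steps at C20 and the C19 tert-butyl ester.

Alternative 3: The cut is C12–C13, and ring C would close last. A Lewis acid would activate a C12 aldehyde on the C9 side chain. C13, the γ-carbon of an allylic silane built into a ring D cyclopentene (C16=C13, silicon on C17), would attack it. This forms C12–C13, closes the bicyclo[3.2.1]octane, moves the alkene to C16=C17 and gives alcohol A3.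
- Merits: the allylic silane dictates the regiochemistry at C13, and the exocyclic methylene appears in the same mild step. This is better than the chosen ring D sequence, which needs three steps for the alkyne and a kinetic enolisation.
- Weak points: rings A, B and D with six stereocentres must exist before the key step. The C4/C10 pair and the trans A/B fusion are again left to unspecified chemistry. C8 becomes a spiro centre set between two nearly equal methylene arms. The C12 alcohol needs a further oxidation, and the allylic silane can be lost by protodesilylation.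
- Comparison: the chosen plan spends its key step on rings A and B, where the difficulty lies. It accepts a longer ring D sequence with a regiochemical risk that has a fallback.

Key step: step 12

Remark: atoms carry gibberellane numbers (C1–C20) in every intermediate; α/β follow the usual gibberellin drawing (C19 and C20 α; H-5, H-9, the natural C7 carboxyl and the C15–C16 bridge β); TBDPS = tert-butyldiphenylsilyl; tert-butyl 2-methyl-3-oxobutanoate (15) is taken to be purchasable.

Step 1
Reactants: 1 2-(3-methoxyphenyl)ethan-1-ol
Product: 3 3-(2-hydroxyethyl)cyclohex-2-en-1-one, via methoxycyclohexa-1,4-diene 2 (not isolated)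
Conditions: Li, NH3 (l), t-BuOH, THF, −78 → −33 °C; then 2 M HCl, THF, rt
Reagents that add atoms: water, O
Why: Birch reduction of the anisole leaves the methoxy- and alkyl-bearing carbons unsaturated; aqueous acid hydrolyses the enol ether and moves the remaining alkene into conjugation, giving the 3-substituted cyclohexenone.

Step 2
Reactants: 3 3-(2-hydroxyethyl)cyclohex-2-en-1-one
Product: 4 3-[2-(TBDPS-oxy)ethyl]cyclohex-2-en-1-one
Conditions: t-BuPh2SiCl, imidazole, DMF, rt
Reagents that add atoms: tert-butyl(chloro)diphenylsilane, CC(C)(C)[Si](Cl)(c1ccccc1)c1ccccc1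
Why: Standard silylation of the primary alcohol; this silyl ether should survive amide bases, trifluoroacetic acid, peroxide oxidation, metathesis and the manganese step and is removed later by fluoride alone.

Step 3
Reactants: 4 3-[2-(TBDPS-oxy)ethyl]cyclohex-2-en-1-one
Product: 5 (1R)-3-[2-(TBDPS-oxy)ethyl]cyclohex-2-en-1-ol
Conditions: (S)-2-methyl-CBS-oxazaborolidine (10 mol %), BH3·SMe2, THF, −30 °C
Reagents that add atoms: none
Why: Corey–Bakshi–Shibata reduction: the alkenyl side of the enone acts as the large group, so the (S)-catalyst should deliver hydride to give the (R)-allylic alcohol; this carbinol (C11) is the only source of absolute configuration in the route.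

Step 4
Reactants: 5 (1R)-3-[2-(TBDPS-oxy)ethyl]cyclohex-2-en-1-ol; 6 but-3-enoic acid
Product: 7 (1R)-3-[2-(TBDPS-oxy)ethyl]cyclohex-2-en-1-yl but-3-enoate
Conditions: DCC, DMAP (5 mol %), CH2Cl2, 0 °C
Reagents that add atoms: none
Why: Steglich esterification with little DMAP at low temperature, to avoid isomerisation of the but-3-enoate to the crotonate; the C11 configuration is untouched.

Step 5
Reactants: 7 (1R)-3-[2-(TBDPS-oxy)ethyl]cyclohex-2-en-1-yl but-3-enoate
Product: 10 (2R)-2-{(1R)-1-[2-(TBDPS-oxy)ethyl]cyclohex-2-en-1-yl}but-3-enoic acid, via (E)-silyl ketene acetal 8 (not isolated), via trimethylsilyl ester 9 (not isolated)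
Conditions: LiN(iPr)2, Me3SiCl, THF, −78 → 60 °C; then 1 M HCl
Reagents that add atoms: none
Why: Ireland–Claisen rearrangement: kinetic deprotonation in THF should give the (E)-silyl ketene acetal (vinyl trans to OSi), and the [3,3] shift through a chair-like transition state with the vinyl group turned away from the cyclohexene ring forms C6–C8 on the face that carried the ester oxygen. This transfers the C11 configuration to the quaternary C8 (R) and sets C6 (R), the relative configuration in which C7 will lie cis to C14 on ring B; acidic work-up hydrolyses the silyl ester.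

Step 6
Reactants: 10 (2R)-2-{(1R)-1-[2-(TBDPS-oxy)ethyl]cyclohex-2-en-1-yl}but-3-enoic acid
Product: 11 tert-butyl (2R)-2-{(1R)-1-[2-(TBDPS-oxy)ethyl]cyclohex-2-en-1-yl}but-3-enoate
Conditions: Cl3CC(=NH)OtBu, BF3·OEt2 (cat.), CH2Cl2/cyclohexane, rt
Reagents that add atoms: tert-butyl 2,2,2-trichloroacetimidate, CC(C)(C)OC(=N)C(Cl)(Cl)Cl
Why: O-alkylation of the carboxylic acid by a tert-butyl cation donor avoids acyl substitution at the hindered C7; the ester masks the acid during the oxidation.

Step 7
Reactants: 11 tert-butyl (2R)-2-{(1R)-1-[2-(TBDPS-oxy)ethyl]cyclohex-2-en-1-yl}but-3-enoate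
Product: 13 tert-butyl (2R)-2-{(1R)-1-[2-(TBDPS-oxy)ethyl]-4-oxocyclohex-2-en-1-yl}but-3-enoate, via C12 tert-butyl peroxide 12 (not isolated)
Conditions: Rh2(cap)4 (cap = caprolactamate, 1 mol %), t-BuOOH (aq.), K2CO3, CH2Cl2, rt
Reagents that add atoms: tert-butyl hydroperoxide, CC(C)(C)OO
Why: Allylic C–H oxidation by tert-butylperoxyl radicals: C12 is the only allylic methylene of the ring alkene (C8 is quaternary), and the mixed peroxide collapses to the enone. The C6–H, although allylic to the vinyl group, is α to the ester and flanked by C8, so it is electron-poor and shielded.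

Step 8
Reactants: 13 tert-butyl (2R)-2-{(1R)-1-[2-(TBDPS-oxy)ethyl]-4-oxocyclohex-2-en-1-yl}but-3-enoate
Product: 14 (2R)-2-{(1R)-1-[2-(TBDPS-oxy)ethyl]-4-oxocyclohex-2-en-1-yl}but-3-enoic acid
Conditions: CF3CO2H, CH2Cl2, 0 °C
Reagents that add atoms: none
Why: Acidolysis of the tert-butyl ester with loss of isobutene; the silyl ether, the enone and the monosubstituted alkene should be stable to cold trifluoroacetic acid.

Step 9
Reactants: 15 tert-butyl 2-methyl-3-oxobutanoate; 16 3-chloro-2-(chloromethyl)prop-1-ene
Product: 17 tert-butyl 6-(chloromethyl)-2-methyl-3-oxohept-6-enoate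
Conditions: NaH, THF, 0 °C; n-BuLi, −10 °C; then 16 (3 equiv), −78 → 0 °C
Reagents that add atoms: none
Why: γ-Alkylation of the β-keto ester dianion by one allylic chloride of the symmetrical dichloride forms C1–C2; excess dichloride and a cold quench suppress double alkylation and closure of the remaining enolate onto the second chloride.

Step 10
Reactants: 14 (2R)-2-{(1R)-1-[2-(TBDPS-oxy)ethyl]-4-oxocyclohex-2-en-1-yl}but-3-enoic acid; 17 tert-butyl 6-(chloromethyl)-2-methyl-3-oxohept-6-enoate
Product: 18 tert-butyl 6-{[((2R)-2-{(1R)-1-[2-(TBDPS-oxy)ethyl]-4-oxocyclohex-2-en-1-yl}but-3-enoyl)oxy]methyl}-2-methyl-3-oxohept-6-enoate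
Conditions: Cs2CO3 (0.55 equiv), NaI (cat.), DMF, rt
Reagents that add atoms: none
Why: SN2 alkylation of the caesium carboxylate by the allylic chloride, again without acyl substitution at C7 and without a base strong enough to enolise C6 or the β-keto ester. If part of 14 sits as its conjugate-addition lactone, it should reopen by β-elimination under these conditions.

Step 11
Reactants: 18 tert-butyl 6-{[((2R)-2-{(1R)-1-[2-(TBDPS-oxy)ethyl]-4-oxocyclohex-2-en-1-yl}but-3-enoyl)oxy]methyl}-2-methyl-3-oxohept-6-enoate
Product: 19 (3R)-3-{(1R)-1-[2-(TBDPS-oxy)ethyl]-4-oxocyclohex-2-en-1-yl}-5-[5-(tert-butoxy)-4-methyl-3,5-dioxopentyl]-3,6-dihydro-2H-pyran-2-one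
Conditions: second-generation Grubbs catalyst (5 mol %), 1,4-benzoquinone (10 mol %), toluene (2 mM), 80 °C
Reagents that add atoms: none
Why: Ring-closing metathesis of the vinyl group with the 1,1-disubstituted alkene gives the six-membered unsaturated lactone. The ring enforces the C5=C10 geometry (C20 cis to C6), and benzoquinone suppresses isomerisation by ruthenium hydrides to the conjugated lactone.

Step 12
Reactants: 19 (3R)-3-{(1R)-1-[2-(TBDPS-oxy)ethyl]-4-oxocyclohex-2-en-1-yl}-5-[5-(tert-butoxy)-4-methyl-3,5-dioxopentyl]-3,6-dihydro-2H-pyran-2-one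
Product: 20 ring A/B/C lactone (3,12-dione; 19-tert-butyl ester; C7 lactonised to the C20 oxygen; 16-O-TBDPS)
Conditions: Mn(OAc)3·2H2O (2.2 equiv), degassed EtOH (5 mM), 25 → 50 °C
Reagents that add atoms: none
Why: Oxidative radical polycyclisation: Mn(OAc)3 oxidises the manganese enolate of the β-keto ester to the electrophilic C4 radical, which adds 6-endo to C5 of the electron-rich trisubstituted C5=C10 alkene (C4–C5, ring A) and ignores the electron-poor enone; the tertiary, nucleophilic C10 radical then adds 5-exo to the enone β-carbon C9 (C9–C10, ring B), and the C11 α-keto radical takes hydrogen from ethanol, whose hydroxyethyl radical consumes the second equivalent of oxidant. The closest known reaction type is the Mn(OAc)3 tandem 6-endo/5-exo cyclisation of unsaturated 2-substituted β-keto esters to trans-fused bicycles with an axial ester; the variations are the alkene held in a lactone ring and the enone terminus. C4 follows from the chair-like 6-endo transition state with the ester axial and the methyl group equatorial, as in the known cases. C5 is set by attack of the radical on the lactone alkene anti to the quaternary C8 substituent on the neighbouring ring carbon C6. C10 is set because the two-atom bridge C8–C9 can reach from C6 to C10 only on the lactone face that carries C8; with the anti attack at C5 this enforces the trans A/B fusion and places C20 cis to C19. C9 follows from the 5-exo closure onto the ring alkene from a tether on C8, which can only give the cis B/C fusion with C10 trans to the C15 arm. The step needs 6-endo over 5-exo regioselectivity (secured by the 1,1-disubstituted proximal alkene carbon and the ketone inside the forming ring), a C15 arm without π-bonds so that the C11 radical has no partner, and ring B closure faster than hydrogen transfer to C10, which is helped by the polarity match and by the diaxial placement of C4 and C8 on the lactone that the anti addition produces.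

Step 13
Reactants: 20 ring A/B/C lactone (3,12-dione)
Product: 21 12-ethylene ketal of 20
Conditions: Me3SiOCH2CH2OSiMe3, Me3SiOTf (cat.), CH2Cl2, −78 → −20 °C
Reagents that add atoms: 1,2-bis(trimethylsilyloxy)ethane, C[Si](C)(C)OCCO[Si](C)(C)C
Why: Silyl-transfer ketalisation at low temperature should discriminate the unhindered C12 ketone from the neopentyl C3 ketone of the β-keto ester; no alkoxide is present, so the C3/C4 β-keto ester is not exposed to retro-Claisen cleavage.

Step 14
Reactants: 21 12-ethylene ketal of 20
Product: 22 C2=C3 enol triflate of 21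
Conditions: KN(SiMe3)2, PhNTf2, THF, −78 °C
Reagents that add atoms: N-phenylbis(trifluoromethanesulfonimide), O=S(=O)(N(c1ccccc1)S(=O)(=O)C(F)(F)F)C(F)(F)F
Why: C3 can enolise only toward C2 because C4 is quaternary, and the lactone has no enolisable α-hydrogen because C6 is a bridgehead; the hindered amide base should therefore give a single enolate, trapped as the enol triflate.

Step 15
Reactants: 22 C2=C3 enol triflate of 21
Product: 23 3-deoxy lactone (C2 and C3 methylene; 12-ketal; 16-O-TBDPS)
Conditions: H2 (1 atm), PtO2, NaHCO3, EtOAc, rt
Reagents that add atoms: none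
Why: Hydrogenation of an enol triflate over platinum cleaves the C–O bond and saturates C2=C3, removing the C3 oxygen in one operation before any alkene or alkyne is present; bicarbonate takes up the triflic acid so that ketal, tert-butyl ester and silyl ether survive.

Step 16
Reactants: 23 3-deoxy lactone (12-ketal; 16-O-TBDPS)
Product: 24 C16 primary alcohol
Conditions: Bu4NF, AcOH (1:1), THF, rt
Reagents that add atoms: none
Why: Fluoride cleavage of the silyl ether; buffering with acetic acid keeps the alkoxide concentration low so that the C16 alcohol does not transacylate the strained lactone.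

Step 17
Reactants: 24 C16 primary alcohol
Product: 25 C16 aldehyde
Conditions: Dess–Martin periodinane, CH2Cl2, 0 °C → rt
Reagents that add atoms: none
Why: Dess–Martin oxidation of the primary alcohol to the aldehyde under neutral conditions; ketal, lactone and tert-butyl ester are inert.

Step 18
Reactants: 25 C16 aldehyde
Product: 26 terminal alkyne (C8 propargyl; 12-ketal)
Conditions: Me3SiCHN2, LiN(iPr)2, THF, −78 → 0 °C
Reagents that add atoms: (trimethylsilyl)diazomethane, C[Si](C)(C)C=[N+]=[N-]
Why: Colvin rearrangement: lithiated trimethylsilyldiazomethane adds to the aldehyde at −78 °C, loss of silanolate and dinitrogen and a 1,2-hydrogen shift give the terminal alkyne (C17 added); lactone and ester should not react at this temperature.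

Step 19
Reactants: 26 terminal alkyne (12-ketal)
Product: 27 12-ketone with C8 propargyl group
Conditions: PPTS, acetone/H2O, 50 °C
Reagents that add atoms: water, O
Why: Mild acid-catalysed hydrolysis of the dioxolane; the tert-butyl ester, the lactone and the alkyne tolerate pyridinium tosylate.

Step 20
Reactants: 27 12-ketone with C8 propargyl group
Product: 28 C12=C13 tert-butyldimethylsilyl enol ether
Conditions: LiN(SiMe3)2, THF, −78 °C; then t-BuMe2SiOTf
Reagents that add atoms: tert-butyldimethylsilyl trifluoromethanesulfonate, CC(C)(C)[Si](C)(C)OS(=O)(=O)C(F)(F)F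
Why: Kinetic deprotonation of the C12 ketone: C13 is an unhindered methylene, whereas C11 is flanked by C9 with its two quaternary neighbours and lies under the C20 lactone bridge, so the bulky amide should take a C13 proton. The lactone has no α-hydrogen to compete and the silazide is too weak a base to metalate the alkyne appreciably; the enolate is fixed as the silyl enol ether.

Step 21
Reactants: 28 C12=C13 tert-butyldimethylsilyl enol ether
Product: 29 tetracyclic lactone (ring D closed; 12-ketone; 16-ene; 19-tert-butyl ester)
Conditions: Ph3PAuNTf2 (5 mol %), CH2Cl2/MeOH (10:1), rt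
Reagents that add atoms: none
Why: Gold-catalysed 5-exo-dig carbocyclisation of a silyl enol ether onto a terminal alkyne (Conia-ene type): C13 attacks the gold-activated C16, methanol takes the silyl group and protonates the vinylgold, giving ring D with the exocyclic C16=C17 methylene. The bridge can form only with C16 cis to C15, which sets C13.

Step 22
Reactants: 29 tetracyclic lactone
Product: 31 C20 alcohol C7 acid with natural C6 configuration (19-tert-butyl ester), via methyl ester 30 (not isolated)
Conditions: NaOMe, MeOH, 65 °C; then NaOH, H2O, 65 °C; HCl to pH 4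
Reagents that add atoms: sodium hydroxide, [Na+].[OH-]
Why: Methoxide opens the strained lactone to the C7 methyl ester and the C20 alkoxide; the ester enolises and C6 should settle in the natural configuration (C7 trans to C4 and away from C20), after which relactonisation is impossible and the equilibrium is drained. Hydroxide then saponifies the C7 methyl ester, while the neopentyl tert-butyl ester at C19 should resist both acyl transfer and hydrolysis.

Step 23
Reactants: 31 C20 alcohol C7 acid (19-tert-butyl ester)
Product: 32 C20 aldehyde C7 acid (19-tert-butyl ester)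
Conditions: Dess–Martin periodinane, CH2Cl2, 0 °C → rt
Reagents that add atoms: none
Why: Dess–Martin oxidation of the neopentyl C20 alcohol to the non-enolisable aldehyde under neutral conditions, before any acid is applied that could close the alcohol onto C19.

Step 24
Reactants: 32 C20 aldehyde C7 acid (19-tert-butyl ester)
Product: 33 ent-12,20-dioxogibberell-16-ene-7,19-dioic acid (target)
Conditions: 85 % H3PO4 (aq.), toluene, 40 °C
Reagents that add atoms: none
Why: Acidolysis of the tert-butyl ester by alkyl–oxygen cleavage, which needs no attack at the hindered C19 carbonyl; aqueous phosphoric acid is mild enough that the 16-ene, the aldehyde and the ketone should be left alone.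

Compound list

1 | 2-(3-methoxyphenyl)ethan-1-ol | COc1cccc(CCO)c1 | starting material
2 | 2-(5-methoxycyclohexa-1,4-dien-1-yl)ethan-1-ol | COC1=CCC=C(CCO)C1 | intermediate (not isolated)
3 | 3-(2-hydroxyethyl)cyclohex-2-en-1-one | O=C1C=C(CCO)CCC1 | intermediate
4 | 3-{2-[(tert-butyldiphenylsilyl)oxy]ethyl}cyclohex-2-en-1-one | O=C1C=C(CCO[Si](c2ccccc2)(c2ccccc2)C(C)(C)C)CCC1 | intermediate
5 | (1R)-3-{2-[(tert-butyldiphenylsilyl)oxy]ethyl}cyclohex-2-en-1-ol | O[C@H]1C=C(CCO[Si](c2ccccc2)(c2ccccc2)C(C)(C)C)CCC1 | intermediate
6 | but-3-enoic acid | C=CCC(=O)O | starting material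
7 | (1R)-3-{2-[(tert-butyldiphenylsilyl)oxy]ethyl}cyclohex-2-en-1-yl but-3-enoate | C=CCC(=O)O[C@H]1C=C(CCO[Si](c2ccccc2)(c2ccccc2)C(C)(C)C)CCC1 | intermediate
8 | (E)-silyl ketene acetal: (1R)-3-{2-[(tert-butyldiphenylsilyl)oxy]ethyl}-1-{[(1E)-1-(trimethylsilyloxy)buta-1,3-dien-1-yl]oxy}cyclohex-2-ene | C=C/C=C(\O[C@H]1C=C(CCO[Si](c2ccccc2)(c2ccccc2)C(C)(C)C)CCC1)O[Si](C)(C)C | intermediate (not isolated)
9 | trimethylsilyl (2R)-2-[(1R)-1-{2-[(tert-butyldiphenylsilyl)oxy]ethyl}cyclohex-2-en-1-yl]but-3-enoate | CC(C)(C)[Si](c1ccccc1)(c1ccccc1)OCC[C@]1(C=CCCC1)[C@@H](C=C)C(=O)O[Si](C)(C)C | intermediate (not isolated)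
10 | (2R)-2-[(1R)-1-{2-[(tert-butyldiphenylsilyl)oxy]ethyl}cyclohex-2-en-1-yl]but-3-enoic acid | CC(C)(C)[Si](c1ccccc1)(c1ccccc1)OCC[C@]1(C=CCCC1)[C@@H](C=C)C(=O)O | intermediate
11 | tert-butyl (2R)-2-[(1R)-1-{2-[(tert-butyldiphenylsilyl)oxy]ethyl}cyclohex-2-en-1-yl]but-3-enoate | CC(C)(C)[Si](c1ccccc1)(c1ccccc1)OCC[C@]1(C=CCCC1)[C@@H](C=C)C(=O)OC(C)(C)C | intermediate
12 | tert-butyl (2R)-2-[(1R)-4-(tert-butylperoxy)-1-{2-[(tert-butyldiphenylsilyl)oxy]ethyl}cyclohex-2-en-1-yl]but-3-enoate (both epimers at the peroxide carbon, C12) | CC(C)(C)[Si](c1ccccc1)(c1ccccc1)OCC[C@]1(C=CC(OOC(C)(C)C)CC1)[C@@H](C=C)C(=O)OC(C)(C)C | intermediate (not isolated)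
13 | tert-butyl (2R)-2-[(1R)-1-{2-[(tert-butyldiphenylsilyl)oxy]ethyl}-4-oxocyclohex-2-en-1-yl]but-3-enoate | CC(C)(C)[Si](c1ccccc1)(c1ccccc1)OCC[C@]1(C=CC(=O)CC1)[C@@H](C=C)C(=O)OC(C)(C)C | intermediate
14 | (2R)-2-[(1R)-1-{2-[(tert-butyldiphenylsilyl)oxy]ethyl}-4-oxocyclohex-2-en-1-yl]but-3-enoic acid | CC(C)(C)[Si](c1ccccc1)(c1ccccc1)OCC[C@]1(C=CC(=O)CC1)[C@@H](C=C)C(=O)O | intermediate
15 | tert-butyl 2-methyl-3-oxobutanoate | CC(=O)C(C)C(=O)OC(C)(C)C | starting material
16 | 3-chloro-2-(chloromethyl)prop-1-ene | C=C(CCl)CCl | starting material
17 | tert-butyl 6-(chloromethyl)-2-methyl-3-oxohept-6-enoate (racemic at C2) | CC(C(=O)OC(C)(C)C)C(=O)CCC(=C)CCl | intermediate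
18 | tert-butyl 6-{[((2R)-2-{(1R)-1-[2-(tert-butyldiphenylsilyloxy)ethyl]-4-oxocyclohex-2-en-1-yl}but-3-enoyl)oxy]methyl}-2-methyl-3-oxohept-6-enoate (both epimers at the keto ester α-carbon, C4) | CC(C)(C)[Si](c1ccccc1)(c1ccccc1)OCC[C@]1(C=CC(=O)CC1)[C@@H](C=C)C(=O)OCC(=C)CCC(=O)C(C)C(=O)OC(C)(C)C | intermediate
19 | (3R)-3-{(1R)-1-[2-(tert-butyldiphenylsilyloxy)ethyl]-4-oxocyclohex-2-en-1-yl}-5-[5-(tert-butoxy)-4-methyl-3,5-dioxopentyl]-3,6-dihydro-2H-pyran-2-one (both C4 epimers; precursor of the key step) | CC(C)(C)[Si](c1ccccc1)(c1ccccc1)OCC[C@]1(C=CC(=O)CC1)[C@H]1C=C(CCC(=O)C(C)C(=O)OC(C)(C)C)COC1=O | intermediate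
20 | ring A/B/C lactone (product of the key step): tert-butyl 16-(tert-butyldiphenylsilyloxy)-3,12-dioxo-13,16-seco-17-nor-6-epi-ent-gibberellan-19-oate with C7 (α) lactonised to the C20 oxygen; C4, C5, C8, C9, C10 as in the target | CC(C)(C)[Si](c1ccccc1)(c1ccccc1)OCC[C@]23CCC(=O)C[C@H]2[C@]1(COC4=O)CCC(=O)[C@@](C)(C(=O)OC(C)(C)C)[C@H]1[C@H]34 | intermediate
21 | 12,12-ethylenedioxy derivative of 20 (C3 ketone free) | CC(C)(C)[Si](c1ccccc1)(c1ccccc1)OCC[C@]23CCC5(OCCO5)C[C@H]2[C@]1(COC4=O)CCC(=O)[C@@](C)(C(=O)OC(C)(C)C)[C@H]1[C@H]34 | intermediate
22 | C2=C3 enol triflate of 21 (3-trifluoromethanesulfonyloxy-2-ene) | CC(C)(C)[Si](c1ccccc1)(c1ccccc1)OCC[C@]23CCC5(OCCO5)C[C@H]2[C@]1(COC4=O)CC=C(OS(=O)(=O)C(F)(F)F)[C@@](C)(C(=O)OC(C)(C)C)[C@H]1[C@H]34 | intermediate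
23 | 3-deoxy lactone: tert-butyl 16-(tert-butyldiphenylsilyloxy)-12,12-ethylenedioxy-13,16-seco-17-nor-6-epi-ent-gibberellan-19-oate 7,20-lactone | CC(C)(C)[Si](c1ccccc1)(c1ccccc1)OCC[C@]23CCC5(OCCO5)C[C@H]2[C@]1(COC4=O)CCC[C@@](C)(C(=O)OC(C)(C)C)[C@H]1[C@H]34 | intermediate
24 | 16-hydroxy analogue of 23 (primary alcohol on the C15–C16 arm) | OCC[C@]23CCC5(OCCO5)C[C@H]2[C@]1(COC4=O)CCC[C@@](C)(C(=O)OC(C)(C)C)[C@H]1[C@H]34 | intermediate
25 | 16-aldehyde (C8–CH2–CHO) | O=CC[C@]23CCC5(OCCO5)C[C@H]2[C@]1(COC4=O)CCC[C@@](C)(C(=O)OC(C)(C)C)[C@H]1[C@H]34 | intermediate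
26 | terminal alkyne (C8–CH2–C≡CH; 12-ketal) | C#CC[C@]23CCC5(OCCO5)C[C@H]2[C@]1(COC4=O)CCC[C@@](C)(C(=O)OC(C)(C)C)[C@H]1[C@H]34 | intermediate
27 | 12-ketone with C8 propargyl group: tert-butyl 12-oxo-13,16-seco-6-epi-ent-gibberell-16-yn-19-oate 7,20-lactone | C#CC[C@]23CCC(=O)C[C@H]2[C@]1(COC4=O)CCC[C@@](C)(C(=O)OC(C)(C)C)[C@H]1[C@H]34 | intermediate
28 | C12=C13 tert-butyldimethylsilyl enol ether of 27 | C#CC[C@]23CC=C(O[Si](C)(C)C(C)(C)C)C[C@H]2[C@]1(COC4=O)CCC[C@@](C)(C(=O)OC(C)(C)C)[C@H]1[C@H]34 | intermediate
29 | tetracyclic lactone: tert-butyl 12-oxo-6-epi-ent-gibberell-16-en-19-oate with C7 (α) lactonised to the C20 oxygen | C=C1C[C@]23C[C@H]1C(=O)C[C@H]2[C@]1(COC4=O)CCC[C@@](C)(C(=O)OC(C)(C)C)[C@H]1[C@H]34 | intermediate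
30 | 19-tert-butyl 7-methyl ent-20-hydroxy-12-oxogibberell-16-ene-7,19-dioate (natural C6 configuration, C7 β) | C=C1C[C@]23C[C@H]1C(=O)C[C@H]2[C@]1(CO)CCC[C@@](C)(C(=O)OC(C)(C)C)[C@H]1[C@@H]3C(=O)OC | intermediate (not isolated)
31 | 19-tert-butyl hydrogen ent-20-hydroxy-12-oxogibberell-16-ene-7,19-dioate | C=C1C[C@]23C[C@H]1C(=O)C[C@H]2[C@]1(CO)CCC[C@@](C)(C(=O)OC(C)(C)C)[C@H]1[C@@H]3C(=O)O | intermediate
32 | 19-tert-butyl hydrogen ent-12,20-dioxogibberell-16-ene-7,19-dioate | C=C1C[C@]23C[C@H]1C(=O)C[C@H]2[C@]1(C=O)CCC[C@@](C)(C(=O)OC(C)(C)C)[C@H]1[C@@H]3C(=O)O | intermediate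
33 | ent-12,20-dioxogibberell-16-ene-7,19-dioic acid (CNP0412196.1) | C=C1C[C@]23C[C@H]1C(=O)C[C@H]2[C@]1(C=O)CCC[C@@](C)(C(=O)O)[C@H]1[C@@H]3C(=O)O | target

Total step count: 24. Longest linear sequence: 23 steps (steps 1–8 and 10–24); step 9 is a one-step branch.

Least certain steps

Step 12 (key step). The tertiary C10 radical may be reduced by the solvent or oxidised before it closes ring B, which would stop the chain after ring A. The C4 radical may also add to C5 on the face syn to C8, which would give the cis A/B series. The fallback starts the same chain reductively and sets out from 19. Bromination at C4 (N-bromosuccinimide, Mg(ClO4)2 cat., EtOAc) would give the α-bromo β-keto ester F1. Slow addition of (Me3Si)3SiH with Et3B and air in benzene at high dilution abstracts bromine; the C4 radical runs through the same 6-endo and 5-exo closures and the C11 radical is reduced by the silane. This returns to the route at 20, with the hydrogen donor under concentration control.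

Step 5. Chair and boat transition states, or the two ketene acetal geometries, may be discriminated too weakly, so that the C6 epimer forms alongside 10. The fallback replaces kinetic control by equilibration in a ring and sets out from 14, carried through steps 6–8 as the epimer mixture. An amine base (DBU, CH2Cl2) should add the carboxylate to C9 and give the cis-fused keto lactone F2. Its C6 proton is exchangeable, and the vinyl group should settle on the convex face, cis to the C15 arm, which is the configuration required. F2 then replaces 14 in step 10: Cs2CO3 reopens it by β-elimination and the carboxylate is alkylated by 17, returning to the route at 18.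

Step 20. Deprotonation may occur at C11, or the enolate may equilibrate. Gold catalysis in step 21 would then close the isomeric bridged ring through C11. The fallback fixes the regiochemistry thermodynamically and sets out from 27. Condensation with tert-butoxybis(dimethylamino)methane (toluene, 80 °C) is reversible, and a planar aminomethylene group cannot sit at C11 beside C9 and C10, so it should give the C13 enaminone F3. Mild aqueous acid gives the hydroxymethylene ketone F4. Ph3PAuNTf2 closes ring D by Conia-ene cyclisation of this 1,3-dicarbonyl onto the alkyne and gives the C13-formyl tetracycle F5. Decarbonylation with RhCl(PPh3)3 (1 equiv, toluene, reflux) returns to the route at 29.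

Step 22. The C20 alkoxide may attack the C19 ester with loss of tert-butoxide and close the 19,20-lactone. C6 may also fail to equilibrate fully. The fallback accepts the acyl transfer and sets out from 29. Prolonged treatment with the same bases followed by acidification would give the 19,20-lactone 7-acid F6 with natural C6. F6 is opened with aqueous KOH, and the C20 carbinol of the dipotassium salt is oxidised without acidification by the Parikh–Doering method (SO3·pyridine, DMSO, Et3N). Acidification at the end returns to the route at 33 and makes step 24 unnecessary.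

Step 15. Hydrogenolysis may stop at the alkene or revert to the ketone by S–O cleavage, or the phenyl groups on silicon may be hydrogenated. The fallback removes the C3 oxygen by a radical deoxygenation and sets out from 21. LiAlH(OtBu)3 (THF, 0 °C) reduces the C3 ketone without touching lactone or ester and gives the C3 alcohol F7 (either epimer serves). 1,1'-Thiocarbonyldiimidazole with DMAP gives the imidazolylthiocarbonate F8, made without strong base so that no retro-aldol opening of ring A occurs. Barton–McCombie reduction (Bu3SnH, AIBN, toluene, 100 °C) returns to the route at 23.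

Further compounds

F1 | step 12 | α-bromo β-keto ester: (3R)-3-{(1R)-1-[2-(tert-butyldiphenylsilyloxy)ethyl]-4-oxocyclohex-2-en-1-yl}-5-[4-bromo-5-(tert-butoxy)-4-methyl-3,5-dioxopentyl]-3,6-dihydro-2H-pyran-2-one (both C4 epimers) | CC(C)(C)[Si](c1ccccc1)(c1ccccc1)OCC[C@]1(C=CC(=O)CC1)[C@H]1C=C(CCC(=O)C(C)(Br)C(=O)OC(C)(C)C)COC1=O
F2 | step 5 | cis-fused keto lactone: 3a-[2-(tert-butyldiphenylsilyloxy)ethyl]-3-ethenylhexahydro-1-benzofuran-2,6-dione, vinyl cis to the 3a side chain (C6 R, C8 S in gibberellane numbering) | CC(C)(C)[Si](c1ccccc1)(c1ccccc1)OCC[C@]12CCC(=O)C[C@H]1OC(=O)[C@@H]2C=C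
F3 | step 20 | C13 (E)-dimethylaminomethylene derivative of 27 | C#CC[C@]23C/C(=C\N(C)C)C(=O)C[C@H]2[C@]1(COC4=O)CCC[C@@](C)(C(=O)OC(C)(C)C)[C@H]1[C@H]34
F4 | step 20 | C13 hydroxymethylene derivative of 27 (enol form of the 13-formyl ketone) | C#CC[C@]23C/C(=C/O)C(=O)C[C@H]2[C@]1(COC4=O)CCC[C@@](C)(C(=O)OC(C)(C)C)[C@H]1[C@H]34
F5 | step 20 | 13-formyl derivative of 29 (bridgehead aldehyde, ring D closed) | C=C1C[C@]23C[C@@]1(C=O)C(=O)C[C@H]2[C@]1(COC4=O)CCC[C@@](C)(C(=O)OC(C)(C)C)[C@H]1[C@H]34
F6 | step 22 | ent-20-hydroxy-12-oxogibberell-16-ene-7,19-dioic acid 19,20-lactone (natural C6) | C=C1C[C@]23C[C@H]1C(=O)C[C@H]2[C@]1(CO4)CCC[C@@](C)(C4=O)[C@H]1[C@@H]3C(=O)O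
F7 | step 15 | 3-hydroxy analogue of 21 (C3 alcohol, either epimer) | CC(C)(C)[Si](c1ccccc1)(c1ccccc1)OCC[C@]23CCC5(OCCO5)C[C@H]2[C@]1(COC4=O)CCC(O)[C@@](C)(C(=O)OC(C)(C)C)[C@H]1[C@H]34
F8 | step 15 | 3-O-(imidazol-1-ylthiocarbonyl) derivative of F7 | CC(C)(C)[Si](c1ccccc1)(c1ccccc1)OCC[C@]23CCC5(OCCO5)C[C@H]2[C@]1(COC4=O)CCC(OC(=S)n6ccnc6)[C@@](C)(C(=O)OC(C)(C)C)[C@H]1[C@H]34
A1 | alternative 1 | ring A/B/C 7-acid with C13=C14 alkene (12-ketal, C20 silyl ether, silylated propargyl arm, 19-methyl ester) | C[Si](C)(C)C#CC[C@]23C=CC4(OCCO4)C[C@H]2[C@]1(CO[Si](C)(C)C(C)(C)C)CCC[C@@](C)(C(=O)OC)[C@H]1[C@@H]3C(=O)O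
A2 | alternative 2 | cyclobutane photoadduct with C20 pivalate (12-ketone, propargyl arm, 7,19-dimethyl ester) | C#CC[C@@]12CCC(=O)[C@H]3[C@H](OC(=O)C(C)(C)C)[C@]4(CCC[C@@](C)(C(=O)OC)[C@H]4[C@@H]1C(=O)OC)[C@@H]23
A3 | alternative 3 | tetracyclic C12 alcohol with 16-methylene (C20 silyl ether, 7,19-dimethyl ester) | C=C1C[C@]23C[C@H]1[C@@H](O)C[C@H]2[C@]1(CO[Si](C)(C)C(C)(C)C)CCC[C@@](C)(C(=O)OC)[C@H]1[C@@H]3C(=O)OC
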